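## Retrosynthetic overview

- Chain numbering runs C1≡C2 to C15. Ring A is C7–O–C10 and ring B is C9–O–C12. The rings are closed B first, then A, as in the presumed biogenesis from a linear C15 enyne.
- Ring A (last): C10–OH adds 5-exo-dig, anti, to the C6≡C7 alkyne. This gives the 6Z enol ether only after all electrophilic bromine chemistry is finished.
- Ring B and both C–Br bonds (one step): Br2 acts on an acyclic cis-8,9-epoxy-12E-ene. A bromonium ion forms at C12=C13, the epoxide oxygen closes on C12, and bromide opens the oxonium ion at propargylic C8.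
- The epoxide comes from OH-directed epoxidation of a linear (3Z,8Z,12E)-trienediyn-10-ol. C10 is the only catalyst-set stereocentre and relays to C8, C9, C12 and C13.
- The C15 chain is C6 ((E)-hex-3-enal) + C4 (butadiyne) + C3 ((Z)-1,3-dichloropropene) + C2 (ethynylsilane).

Assumption: the SMILES is read as (3Z,6Z,8S,9R,10S,12R,13S), and the sense of induction of (R)-BINOL is taken from the usual model for zinc alkynylide additions (the antipodal ligand costs the same).

## Route

Step 1
Reactants: 1 (E)-hex-3-en-1-ol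
Product: 2 (E)-hex-3-enal
Conditions: IBX (1.3 equiv), DMSO, rt, 2 h; pentane extraction, used at once
Reagents that add atoms: none
Why: Hypervalent-iodine alcohol oxidation is neutral and stops at the aldehyde, so the β,γ-olefin neither moves into conjugation nor loses its E geometry, and no stereocentre is formed.

Step 2
Reactants: 3 1,4-bis(trimethylsilyl)buta-1,3-diyne
Product: 5 buta-1,3-diyn-1-yl(trimethyl)silane, via lithium silyldiynide 4 (not isolated)
Conditions: MeLi·LiBr (1.0 equiv), Et2O, rt, 3 h; sat. aq NH4Cl, 0 °C; dried Et2O solution used directly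
Reagents that add atoms: none
Why: In this nucleophilic monodesilylation MeLi attacks one silicon of the symmetric bis-silane, the anionic diynide resists a second attack, and protonation gives the terminal diyne.

Step 3
Reactants: 2 (E)-hex-3-enal; 5 buta-1,3-diyn-1-yl(trimethyl)silane
Product: 7 (5S,7E)-1-(trimethylsilyl)dec-7-ene-1,3-diyn-5-ol, via ethylzinc silyldiynide 6 (not isolated)
Conditions: 5 (2 equiv), Et2Zn (2 equiv), (R)-BINOL (40 mol %), Cy2NH (5 mol %), Et2O, rt, 16 h; Ti(OiPr)4 (1 equiv), 1 h; 2, rt, 4 h; sat. aq NH4Cl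
Reagents that add atoms: none
Why: In this BINOL/Ti(OiPr)4-catalysed asymmetric alkynylzinc addition the (R)-BINOL titanium complex delivers the diynyl group to the Re face of the aldehyde and sets the carbinol (future C10) as S, with about 90% ee expected for linear aliphatic aldehydes.

Step 4
Reactants: 7 (5S,7E)-1-(trimethylsilyl)dec-7-ene-1,3-diyn-5-ol
Product: 9 (3Z,5S,7E)-1-(trimethylsilyl)deca-3,7-dien-1-yn-5-ol, via bis-boryl alkenylborane 8 (not isolated)
Conditions: Sia2BH (2.2 equiv; from BH3·SMe2 + 2-methylbut-2-ene), THF, 0 °C, 2 h; AcOH, 55 °C, 3 h; aq NaHCO3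
Reagents that add atoms: none
Why: In this monohydroboration–protonolysis of a 1-silyl-1,3-diyne the bulky dialkylborane adds syn to the alkyl-substituted triple bond only (boron next to the remaining alkyne), leaves the trans-disubstituted olefin alone, and AcOH replaces boron by hydrogen with retention to give the Z-enyne without touching the carbinol.

Step 5
Reactants: 9 (3Z,5S,7E)-1-(trimethylsilyl)deca-3,7-dien-1-yn-5-ol; 10 (Z)-1,3-dichloropropene
Product: 11 (1Z,6Z,8S,10E)-1-chlorotrideca-1,6,10-trien-4-yn-8-ol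
Conditions: CsF (2 equiv), CuI (20 mol %), NaI (20 mol %), DMF, 0 °C to rt
Reagents that add atoms: none
Why: This fluoride-promoted, CuI-catalysed allylation of an alkynylsilane moves the alkynyl group from silicon to the allylic CH2Cl carbon in a direct SN2 sense, and the vinylic C–Cl bond is inert, so the Z-chloroalkene and the free alcohol survive.

Step 6
Reactants: 11 (1Z,6Z,8S,10E)-1-chlorotrideca-1,6,10-trien-4-yn-8-ol; 12 ethynyl(trimethyl)silane
Product: 14 (3Z,8Z,10S,12E)-pentadeca-3,8,12-triene-1,6-diyn-10-ol, via C1-silyl trienediynol 13 (not isolated)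
Conditions: PdCl2(PhCN)2 (5 mol %), CuI (10 mol %), piperidine, rt; evaporate; K2CO3 (0.2 equiv), MeOH, 0 °C to rt
Reagents that add atoms: none
Why: Sonogashira coupling of a vinyl chloride with weakly ligated palladium in piperidine runs at room temperature with retention of the Z geometry, and catalytic K2CO3/MeOH then removes the C-silyl group before any base-sensitive bromide is present.

Step 7
Reactants: 14 (3Z,8Z,10S,12E)-pentadeca-3,8,12-triene-1,6-diyn-10-ol
Product: 15 (3Z,8S,9R,10S,12E)-8,9-epoxypentadeca-3,12-diene-1,6-diyn-10-ol (cis-epoxide, threo to the carbinol)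
Conditions: Ti(OiPr)4 (1.0 equiv), t-BuOOH (2 equiv, decane), 4 Å MS, CH2Cl2, −20 °C, 48 h; aq tartaric acid
Reagents that add atoms: tert-butyl hydroperoxide, CC(C)(C)OO
Why: Hydroxyl-directed titanium alkoxide/hydroperoxide epoxidation touches only the allylic C8=C9 bond, and A(1,3) strain in the Z-allylic alcohol holds C10–H in the olefin plane so that oxygen arrives on the hydroxyl-bearing face, giving the threo cis-epoxide (8S,9R, about 9:1 expected).

Step 8
Reactants: 15 (3Z,8S,9R,10S,12E)-8,9-epoxypentadeca-3,12-diene-1,6-diyn-10-ol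
Product: 17 (2R,3S,5R)-2-[(1R,5Z)-1-bromoocta-5-ene-2,7-diyn-1-yl]-5-[(1S)-1-bromopropyl]oxolan-3-ol, via bicyclic oxonium bromide 16 (not isolated)
Conditions: Br2 (1.0 equiv, 0.05 M in CH2Cl2, added over 1 h), CH2Cl2 (0.01 M), −78 °C, dark; aq Na2S2O3/NaHCO3
Reagents that add atoms: bromine, BrBr
Why: Proposed new method: Br2 reversibly forms the bromonium ion at the only isolated and most electron-rich olefin, C12=C13, and the epoxide oxygen closes 5-exo on C12 anti to bromine (E-olefin, hence erythro 12R,13S) to give the 1-oxoniabicyclo[3.1.0]hexane 16; in 16 the endo alkynyl arm of the cis-epoxide forces the CHBrEt group onto the opposite, convex face (2,5-trans ring B), and the bromide counter-ion opens the strained oxonium ion by SN2 at the exocyclic, propargylic C8 with inversion while C9–O is retained; any HBr-mediated opening of the epoxide followed by hydroxyl bromoetherification converges on the same product; the closest known reaction type is the bromine-assisted ring expansion of 1,2-epoxy-5-alkenes (intramolecular bromonium-ion-assisted epoxide ring opening).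

Step 9
Reactants: 17 (2R,3S,5R)-2-[(1R,5Z)-1-bromoocta-5-ene-2,7-diyn-1-yl]-5-[(1S)-1-bromopropyl]oxolan-3-ol
Product: 18 (3Z,6Z,8S,9R,10S,12R,13S)-8,13-dibromo-7,10:9,12-diepoxypentadeca-3,6-dien-1-yne (target)
Conditions: AuCl (10 mol %), K2CO3 (10 mol %), MeCN, rt, dark; filtration through Et3N-washed silica
Reagents that add atoms: none
Why: In this gold-catalysed 5-exo-dig hydroalkoxylation monovalent gold activates C6≡C7, the cis-disposed C10–OH attacks C7 anti to the metal, and protodeauration with retention leaves C5 cis to oxygen (6Z), while the carbonate buffer stops acid-catalysed migration of the enol ether and no stereocentre is touched.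

## Compound list

1 | (E)-hex-3-en-1-ol | CC/C=C/CCO | starting material
2 | (E)-hex-3-enal | CC/C=C/CC=O | intermediate
3 | 1,4-bis(trimethylsilyl)buta-1,3-diyne | C[Si](C)(C)C#CC#C[Si](C)(C)C | starting material
4 | lithium 4-(trimethylsilyl)buta-1,3-diyn-1-ide (not isolated) | [Li]C#CC#C[Si](C)(C)C | intermediate
5 | buta-1,3-diyn-1-yl(trimethyl)silane | C#CC#C[Si](C)(C)C | intermediate
6 | ethyl[4-(trimethylsilyl)buta-1,3-diyn-1-yl]zinc (not isolated) | CC[Zn]C#CC#C[Si](C)(C)C | intermediate
7 | (5S,7E)-1-(trimethylsilyl)dec-7-ene-1,3-diyn-5-ol | C[Si](C)(C)C#CC#C[C@@H](O)C/C=C/CC | intermediate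
8 | O-disiamylborinate of (3Z,5S,7E)-3-(disiamylboryl)-1-(trimethylsilyl)deca-3,7-dien-1-yn-5-ol (not isolated) | C[Si](C)(C)C#C/C(B(C(C)C(C)C)C(C)C(C)C)=C\[C@@H](OB(C(C)C(C)C)C(C)C(C)C)C/C=C/CC | intermediate
9 | (3Z,5S,7E)-1-(trimethylsilyl)deca-3,7-dien-1-yn-5-ol | C[Si](C)(C)C#C/C=C\[C@@H](O)C/C=C/CC | intermediate
10 | (Z)-1,3-dichloropropene | Cl/C=C\CCl | starting material
11 | (1Z,6Z,8S,10E)-1-chlorotrideca-1,6,10-trien-4-yn-8-ol | Cl/C=C\CC#C/C=C\[C@@H](O)C/C=C/CC | intermediate
12 | ethynyl(trimethyl)silane | C#C[Si](C)(C)C | starting material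
13 | (3Z,8Z,10S,12E)-1-(trimethylsilyl)pentadeca-3,8,12-triene-1,6-diyn-10-ol (not isolated) | C[Si](C)(C)C#C/C=C\CC#C/C=C\[C@@H](O)C/C=C/CC | intermediate
14 | (3Z,8Z,10S,12E)-pentadeca-3,8,12-triene-1,6-diyn-10-ol | C#C/C=C\CC#C/C=C\[C@@H](O)C/C=C/CC | intermediate
15 | (3Z,8S,9R,10S,12E)-8,9-epoxypentadeca-3,12-diene-1,6-diyn-10-ol | C#C/C=C\CC#C[C@@H]1O[C@@H]1[C@@H](O)C/C=C/CC | intermediate
16 | 1-oxoniabicyclo[3.1.0]hexane bromide: O+ bonded to C8, C9 and C12, C13–Br in place, C10–OH free (not isolated) | C#C/C=C\CC#C[C@@H]1[O+]2[C@@H]([C@@H](Br)CC)C[C@H](O)[C@H]12.[Br-] | intermediate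
17 | (2R,3S,5R)-2-[(1R,5Z)-1-bromoocta-5-ene-2,7-diyn-1-yl]-5-[(1S)-1-bromopropyl]oxolan-3-ol | C#C/C=C\CC#C[C@@H](Br)[C@@H]1O[C@@H]([C@@H](Br)CC)C[C@@H]1O | intermediate
18 | (3Z,6Z,8S,9R,10S,12R,13S)-8,13-dibromo-7,10:9,12-diepoxypentadeca-3,6-dien-1-yne | C#C/C=C\C/C=C1\O[C@H]2C[C@H]([C@@H](Br)CC)O[C@H]2[C@@H]1Br | target

## Step count and risks

Total step count: 9. Longest linear sequence: 8 (1 → 2 → 7 → 9 → 11 → 14 → 15 → 17 → 18).

**Step 8 (most likely to fail).**
- Bromide may collapse on the bromonium ion to give the plain 12,13-dibromide.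
- C10–OH may compete by 5-endo closure.
- The wrong bromonium face may give the 2,5-cis ring, or bromide may open the oxonium ion at C9.

The fallback sets out from 15 and comes back at 17 by decoupling the two events. LiBr/AcOH in THF opens the epoxide by SN2 at the propargylic carbon with inversion. This gives the bromodiol (3Z,8R,9R,10S,12E)-8-bromopentadeca-3,12-diene-1,6-diyne-9,10-diol F1. Ring B is then closed by ordinary hydroxyl bromoetherification with NBS in MeCN at −20 °C, where C9–OH cyclises 5-exo far faster than C10–OH can cyclise 5-endo.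

**Step 9.** The π-acid may ionise or shift the propargylic bromide, or cyclisation may go 6-endo. The fallback sets out from 17 and comes back at 18. It replaces catalysis by stoichiometric oxymercuration and demercuration.
- Hg(OCOCF3)2/Et3N in CH2Cl2 at −40 °C closes ring A by anti oxymercuration.
- Brine exchange gives the isolable vinylmercurial (6E)-6-(chloromercurio)-8,13-dibromo-7,10:9,12-diepoxypentadeca-3,6-dien-1-yne F2.
- Cold alkaline NaBH4 replaces mercury by hydrogen.

**Step 7.** The enyne olefin is deactivated and the Z secondary allylic alcohol is a slow substrate, so the homoallylic C12=C13 bond may be attacked or the threo selectivity may erode. The fallback sets out from 14 and comes back at 15. It masks the competing olefin instead of relying on metal direction.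
- Pyridinium tribromide at −40 °C adds anti to C12=C13 only. This gives the dibromide (3Z,8Z,10S)-12,13-dibromopentadeca-3,8-diene-1,6-diyn-10-ol F3.
- Hydrogen-bond-directed mCPBA epoxidation (threo selectivity about 95:5 for Z-allylic alcohols) gives the dibromo epoxy alcohol (3Z,8S,9R,10S)-12,13-dibromo-8,9-epoxypentadec-3-ene-1,6-diyn-10-ol F4.
- NaI in acetone restores the 12E olefin by stereospecific anti elimination.

Further compounds
F1 | step 8 | (3Z,8R,9R,10S,12E)-8-bromopentadeca-3,12-diene-1,6-diyne-9,10-diol | C#C/C=C\CC#C[C@@H](Br)[C@H](O)[C@@H](O)C/C=C/CC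
F2 | step 9 | (6E)-6-(chloromercurio)-8,13-dibromo-7,10:9,12-diepoxypentadeca-3,6-dien-1-yne | C#C/C=C\C/C([Hg]Cl)=C1\O[C@H]2C[C@H]([C@@H](Br)CC)O[C@H]2[C@@H]1Br
F3 | step 7 | (3Z,8Z,10S)-12,13-dibromopentadeca-3,8-diene-1,6-diyn-10-ol, erythro-12,13 (12R,13S adduct drawn, formed together with the 12S,13R adduct) | C#C/C=C\CC#C/C=C\[C@@H](O)C[C@@H](Br)[C@@H](Br)CC
F4 | step 7 | (3Z,8S,9R,10S)-12,13-dibromo-8,9-epoxypentadec-3-ene-1,6-diyn-10-ol, erythro-12,13 (12R,13S isomer drawn) | C#C/C=C\CC#C[C@@H]1O[C@@H]1[C@@H](O)C[C@@H](Br)[C@@H](Br)CC
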